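**Retrosynthetic overview**

1. Ring C is closed last by O1–C2 bond formation: the A-ring phenol adds to a B-ring quinone-methide-type benzylic cation generated from a racemic 1,3-diarylpropan-1-ol under a chiral Brønsted acid, which sets (2S). This is the quinone-methide counterpart of the oxa-Michael closure of the flavonoid pathway.
2. The diarylpropanol is cut at C4–C4a into a B-ring allylic alcohol and an A-ring aryl bromide (hydroboration, then B-alkyl Suzuki coupling).
3. The A-ring bromide comes from 4-bromoresorcinol; an aromatic Claisen rearrangement of its prenyl ether places the 1,1-dimethylallyl group.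
4. The B-ring piece comes from 2-bromo-4,5-dihydroxybenzaldehyde: the dimethylchromene ring by oxa-6π electrocyclisation of an o-quinone methide (reached from an aryl propargyl ether), the prenyl group by Stille coupling, the C3 unit by vinyl Grignard addition.
5. Ring order: chromene ring first (step 1), ring C last (step 7). No protecting groups are used.

Assumption: 2-bromo-4,5-dihydroxybenzaldehyde, 4-bromoresorcinol, 3-chloro-3-methylbut-1-yne and tributyl(prenyl)stannane are taken as catalogue compounds.
Assumption: the enantiomer of the acid in step 7 is taken to be the one that gives the (2S) product, as judged by the measured sense of induction.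

**Route**

Step 1
Reactants: 1 2-bromo-4,5-dihydroxybenzaldehyde; 2 3-chloro-3-methylbut-1-yne
Product: 5 5-bromo-8-hydroxy-2,2-dimethyl-2H-chromene-6-carbaldehyde, via aryl propargyl ether 3 (not isolated), via o-quinone methide 4 (not isolated)
Conditions: CuCl2·2H2O (1 mol%), DBU (1.1 equiv), MeCN, 0 °C; aqueous wash; then o-xylene, 140 °C
Reagents that add atoms: 3-chloro-3-methylbut-1-yne (compound 2), C#CC(C)(C)Cl
Why: Copper-catalysed O-propargylation takes the more acidic 4-OH (para to CHO), and the aromatic propargyl Claisen rearrangement/[1,5]-H shift then gives o-quinone methide 4, whose oxa-6π electrocyclisation closes the dimethylchromene ring at the only free ortho carbon; this is the ring closure thought to follow dehydrogenation of an o-prenylphenol in nature, reached here without an oxidant.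

Step 2
Reactants: 5 5-bromo-8-hydroxy-2,2-dimethyl-2H-chromene-6-carbaldehyde; 6 tributyl(3-methylbut-2-en-1-yl)stannane
Product: 7 8-hydroxy-2,2-dimethyl-5-(3-methylbut-2-en-1-yl)-2H-chromene-6-carbaldehyde
Conditions: Bu3SnCH2CH=CMe2 (1.3 equiv), Pd(PPh3)4 (5 mol%), DMF, 100 °C
Reagents that add atoms: tributyl(3-methylbut-2-en-1-yl)stannane (compound 6), CCCC[Sn](CCCC)(CCCC)CC=C(C)C
Why: Stille coupling at the C–Br bond activated by the ortho aldehyde; reductive elimination at the unsubstituted allyl terminus gives the linear prenyl group, and the free phenol, aldehyde and chromene are tolerated under these neutral conditions.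

Step 3
Reactants: 7 8-hydroxy-2,2-dimethyl-5-(3-methylbut-2-en-1-yl)-2H-chromene-6-carbaldehyde; 8 vinylmagnesium bromide
Product: 9 rac-1-[8-hydroxy-2,2-dimethyl-5-(3-methylbut-2-en-1-yl)-2H-chromen-6-yl]prop-2-en-1-ol
Conditions: CH2=CHMgBr (2.5 equiv), THF, −78 to 0 °C; aq. NH4Cl
Reagents that add atoms: vinylmagnesium bromide (compound 8), C=C[Mg]Br
Why: Grignard 1,2-addition after the first equivalent has deprotonated the phenol; the carbinol centre is formed racemic on purpose, because step 7 erases and resets it.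

Step 4
Reactants: 10 4-bromobenzene-1,3-diol; 11 1-bromo-3-methylbut-2-ene
Product: 12 2-bromo-5-[(3-methylbut-2-en-1-yl)oxy]phenol
Conditions: NaH (2.1 equiv), DMF, 0 °C; prenyl bromide (1.0 equiv), 0 °C to rt
Reagents that add atoms: 1-bromo-3-methylbut-2-ene (compound 11), CC(C)=CCBr
Why: Williamson etherification of the dianion, in which the less acidic and unhindered phenoxide para to bromine is the stronger nucleophile and is alkylated first, while the phenoxide ortho to bromine stays free.

Step 5
Reactants: 12 2-bromo-5-[(3-methylbut-2-en-1-yl)oxy]phenol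
Product: 13 4-bromo-6-(2-methylbut-3-en-2-yl)benzene-1,3-diol
Conditions: PhNEt2, 190 °C (sealed tube), 2 h
Reagents that add atoms: none
Why: Aromatic Claisen rearrangement ([3,3]) delivers the inverted 1,1-dimethylallyl group to the less hindered ortho carbon (para to the other OH) rather than to the carbon between the two oxygens, and the basic solvent suppresses acid-catalysed cyclisation of the product.

Step 6
Reactants: 9 rac-1-[8-hydroxy-2,2-dimethyl-5-(3-methylbut-2-en-1-yl)-2H-chromen-6-yl]prop-2-en-1-ol; 13 4-bromo-6-(2-methylbut-3-en-2-yl)benzene-1,3-diol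
Product: 15 rac-3-[2,4-dihydroxy-5-(2-methylbut-3-en-2-yl)phenyl]-1-[8-hydroxy-2,2-dimethyl-5-(3-methylbut-2-en-1-yl)-2H-chromen-6-yl]propan-1-ol, via alkylborane 14 (not isolated)
Conditions: 9-BBN (3.3 equiv), THF, 0 °C to rt; MeOH quench; then 13, Pd(OAc)2 (5 mol%), SPhos (10 mol%), aq. K3PO4, THF/DMF, 65 °C
Reagents that add atoms: none
Why: 9-BBN hydroborates only the monosubstituted vinyl group, anti-Markovnikov (the prenyl and chromene alkenes are too hindered; the two OH groups are carried as O–BBN borinates that hydrolyse in the basic medium), and B-alkyl Suzuki–Miyaura coupling then forms C4–C4a; excess borane is quenched before 13 is added so its vinyl group survives, and 15 is purified on Et3N-washed silica because acid cyclises it racemically.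

Step 7
Reactants: 15 rac-3-[2,4-dihydroxy-5-(2-methylbut-3-en-2-yl)phenyl]-1-[8-hydroxy-2,2-dimethyl-5-(3-methylbut-2-en-1-yl)-2H-chromen-6-yl]propan-1-ol
Product: 17 kazinol H, via benzylic cation 16 (not isolated)
Conditions: 3,3'-bis(2,4,6-triisopropylphenyl)-1,1'-binaphthyl-2,2'-diyl N-triflylphosphoramide (5 mol%) as the enantiomer that leads to the (2S) flavan, 5 Å MS, toluene, −40 to −20 °C; Et3N quench
Reagents that add atoms: none
Why: Proposed new method: the benzylic alcohol, para to the chromene oxygen, ionises under the chiral acid to planar cation 16 (a p-quinone methide oxonium), so both enantiomers of 15 converge on one chiral contact ion pair; the phosphoramide anion hydrogen-bonds the A-ring 2-OH (the B-ring OH beside the chromene oxygen is a second anchor) and delivers it 6-exo to one face of C2, setting (2S) in an enantioconvergent dehydrative cyclisation; the closest known reaction types are chiral N-triflylphosphoramide-catalysed intramolecular allylic substitution by phenols giving 2-substituted 2H-chromenes, chiral phosphoric acid-catalysed oxa-1,6-additions to p-quinone methides made in situ, and the racemic acid-catalysed cyclodehydration of 1-aryl-3-(2-hydroxyaryl)propan-1-ols to flavans; the product has no free 4'-OH and does not re-ionise at this temperature.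

**Compound list**

1 | 2-bromo-4,5-dihydroxybenzaldehyde | O=Cc1cc(O)c(O)cc1Br | starting material
2 | 3-chloro-3-methylbut-1-yne | C#CC(C)(C)Cl | starting material
3 | 2-bromo-5-hydroxy-4-[(2-methylbut-3-yn-2-yl)oxy]benzaldehyde (aryl propargyl ether) | O=Cc1cc(O)c(OC(C)(C)C#C)cc1Br | intermediate
4 | 2-bromo-5-hydroxy-3-(3-methylbut-2-en-1-ylidene)-4-oxocyclohexa-1,5-diene-1-carbaldehyde (o-quinone methide) | O=C1C(O)=CC(C=O)=C(Br)C1=CC=C(C)C | intermediate
5 | 5-bromo-8-hydroxy-2,2-dimethyl-2H-chromene-6-carbaldehyde | CC1(C)C=Cc2c(Br)c(C=O)cc(O)c2O1 | intermediate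
6 | tributyl(3-methylbut-2-en-1-yl)stannane | CCCC[Sn](CCCC)(CCCC)CC=C(C)C | starting material
7 | 8-hydroxy-2,2-dimethyl-5-(3-methylbut-2-en-1-yl)-2H-chromene-6-carbaldehyde | CC(C)=CCc1c(C=O)cc(O)c2OC(C)(C)C=Cc12 | intermediate
8 | vinylmagnesium bromide | C=C[Mg]Br | starting material
9 | rac-1-[8-hydroxy-2,2-dimethyl-5-(3-methylbut-2-en-1-yl)-2H-chromen-6-yl]prop-2-en-1-ol | C=CC(O)c1cc(O)c2OC(C)(C)C=Cc2c1CC=C(C)C | intermediate
10 | 4-bromobenzene-1,3-diol (4-bromoresorcinol) | Oc1ccc(Br)c(O)c1 | starting material
11 | 1-bromo-3-methylbut-2-ene (prenyl bromide) | CC(C)=CCBr | starting material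
12 | 2-bromo-5-[(3-methylbut-2-en-1-yl)oxy]phenol | CC(C)=CCOc1ccc(Br)c(O)c1 | intermediate
13 | 4-bromo-6-(2-methylbut-3-en-2-yl)benzene-1,3-diol | C=CC(C)(C)c1cc(Br)c(O)cc1O | intermediate
14 | racemic alkylborane: 9-{3-[(9-borabicyclo[3.3.1]nonan-9-yl)oxy]-3-[8-(9-borabicyclo[3.3.1]nonan-9-yloxy)-2,2-dimethyl-5-(3-methylbut-2-en-1-yl)-2H-chromen-6-yl]propyl}-9-borabicyclo[3.3.1]nonane | CC(C)=CCc1c(C(CCB2C3CCCC2CCC3)OB2C3CCCC2CCC3)cc(OB2C3CCCC2CCC3)c2OC(C)(C)C=Cc12 | intermediate
15 | rac-3-[2,4-dihydroxy-5-(2-methylbut-3-en-2-yl)phenyl]-1-[8-hydroxy-2,2-dimethyl-5-(3-methylbut-2-en-1-yl)-2H-chromen-6-yl]propan-1-ol | C=CC(C)(C)c1cc(CCC(O)c2cc(O)c3OC(C)(C)C=Cc3c2CC=C(C)C)c(O)cc1O | intermediate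
16 | benzylic cation at C2 of the propane chain, stabilised by the chromene oxygen and paired with the chiral phosphoramide anion | C=CC(C)(C)c1cc(CC[CH+]c2cc(O)c3OC(C)(C)C=Cc3c2CC=C(C)C)c(O)cc1O | intermediate
17 | kazinol H, 6-[(2S)-7-hydroxy-6-(2-methylbut-3-en-2-yl)-3,4-dihydro-2H-chromen-2-yl]-2,2-dimethyl-5-(3-methylbut-2-en-1-yl)-2H-chromen-8-ol | C=CC(C)(C)c1cc2c(cc1O)O[C@H](c1cc(O)c3c(c1CC=C(C)C)C=CC(C)(C)O3)CC2 | target

**Step count**

Total: 7 steps. Longest linear sequence: 5 steps (steps 1, 2, 3, 6, 7, from compound 1).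

**Steps most likely to fail, with fallbacks**

Step 7. The enantioselective cyclisation has no direct precedent on this substrate class; low ee, or elimination to the cinnamylphenol, are the likely failures. The fallback fixes the configuration at the carbinol and closes ring C by SN2 displacement instead. It sets out from 7: addition of Zn(CH=CH2)2 in the presence of (+)-MIB, the (2R) enantiomer of 3-exo-morpholinoisoborneol (10 mol%, toluene, 0 °C), gives (1R)-1-[8-hydroxy-2,2-dimethyl-5-(3-methylbut-2-en-1-yl)-2H-chromen-6-yl]prop-2-en-1-ol F1. Hydroboration and Suzuki coupling with 13, exactly as in step 6, lead through the (R)-configured alkylborane F2 to (1R)-3-[2,4-dihydroxy-5-(2-methylbut-3-en-2-yl)phenyl]-1-[8-hydroxy-2,2-dimethyl-5-(3-methylbut-2-en-1-yl)-2H-chromen-6-yl]propan-1-ol F3. Mitsunobu etherification (PPh3, DIAD, THF, −20 °C) then closes the ring with inversion, (R) to (2S), and comes back to the route at 17. Some erosion of ee through partial ionisation of the electron-rich benzylic centre is the residual risk.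

Step 6. The coupling is run on an alkylborane carrying three unprotected hydroxyl groups and an electron-rich bromophenol; slow transmetalation or protodeboronation may defeat it. The fallback replaces the borane by a Heck arylation. It sets out from 9 and 13: Pd(OAc)2, n-Bu4NCl, NaHCO3, DMF, 60 °C; the aryl–palladium species adds to the vinyl group, and β-hydride elimination towards the carbinol followed by tautomerisation gives 3-[2,4-dihydroxy-5-(2-methylbut-3-en-2-yl)phenyl]-1-[8-hydroxy-2,2-dimethyl-5-(3-methylbut-2-en-1-yl)-2H-chromen-6-yl]propan-1-one F4. Reduction with NaBH4 (MeOH, 0 °C) comes back to the route at 15.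

Step 2. The bromide is flanked by two ortho substituents, and prenyl transfer from tin can give some of the branched (1,1-dimethylallyl) isomer. The fallback installs the prenyl group in two stages with no regiochemical ambiguity. It sets out from 5: Stille coupling with CH2=CHCH2SnBu3 (Pd(PPh3)4, DMF, 90 °C) gives 8-hydroxy-2,2-dimethyl-5-(prop-2-en-1-yl)-2H-chromene-6-carbaldehyde F5. Cross-metathesis with 2-methylbut-2-ene (neat, second-generation Grubbs catalyst, 40 °C) converts allyl into prenyl and comes back to the route at 7; the hindered chromene alkene does not take part.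

**Further compounds**

F1 | step 7 | (1R)-1-[8-hydroxy-2,2-dimethyl-5-(3-methylbut-2-en-1-yl)-2H-chromen-6-yl]prop-2-en-1-ol | C=C[C@@H](O)c1cc(O)c2OC(C)(C)C=Cc2c1CC=C(C)C
F2 | step 7 | (R)-configured alkylborane, 9-{(3R)-3-[(9-borabicyclo[3.3.1]nonan-9-yl)oxy]-3-[8-(9-borabicyclo[3.3.1]nonan-9-yloxy)-2,2-dimethyl-5-(3-methylbut-2-en-1-yl)-2H-chromen-6-yl]propyl}-9-borabicyclo[3.3.1]nonane | CC(C)=CCc1c([C@@H](CCB2C3CCCC2CCC3)OB2C3CCCC2CCC3)cc(OB2C3CCCC2CCC3)c2OC(C)(C)C=Cc12
F3 | step 7 | (1R)-3-[2,4-dihydroxy-5-(2-methylbut-3-en-2-yl)phenyl]-1-[8-hydroxy-2,2-dimethyl-5-(3-methylbut-2-en-1-yl)-2H-chromen-6-yl]propan-1-ol | C=CC(C)(C)c1cc(CC[C@@H](O)c2cc(O)c3OC(C)(C)C=Cc3c2CC=C(C)C)c(O)cc1O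
F4 | step 6 | 3-[2,4-dihydroxy-5-(2-methylbut-3-en-2-yl)phenyl]-1-[8-hydroxy-2,2-dimethyl-5-(3-methylbut-2-en-1-yl)-2H-chromen-6-yl]propan-1-one | C=CC(C)(C)c1cc(CCC(=O)c2cc(O)c3OC(C)(C)C=Cc3c2CC=C(C)C)c(O)cc1O
F5 | step 2 | 8-hydroxy-2,2-dimethyl-5-(prop-2-en-1-yl)-2H-chromene-6-carbaldehyde | C=CCc1c(C=O)cc(O)c2OC(C)(C)C=Cc12
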